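## Retrosynthetic overview

1. Structural handle: ring C is the chain O1–C2–C3–C4 strung between C8a and C4a of the phloroglucinol ring A. C2 carries ring B, whose free 4'-OH lies para to C2. O1–C2 and C3–C4 can therefore be cut together into a ring A ortho-quinone methide and a para-hydroxystyrene.
2. C4=O is traced back through C4–OH to C4–OMe. The heterodiene is then the 4-methoxy ortho-quinone methide 13, released from hydroxy acetal 11. Its partner is 4-vinylsyringol 12, and a chiral phosphoric acid sets C2 as S.
3. Acetal 11 comes from aldehyde 9, made by ortho-formylation of the mirror-symmetric phenol 7, whose symmetry fixes 6- over 8-geranyl. Phenol 7 comes from phloroglucinol 1 by bis-MOM/TIPS protection and directed lithiation–geranylation between the MOM ethers.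
4. Ring order: rings A and B are purchased and ring C is the only ring made (step 7). The endgame is silylation, C4 solvolysis, oxidation and deprotection.

Key step: step 7

Notation: geranyl = (2E)-3,7-dimethylocta-2,6-dien-1-yl. Flavonoid numbering is used (O1, C2–C4, C4a, C5–C8, C8a; ring B primed).

The sense of induction of the phosphoric acid cannot be derived with certainty, so whichever of its two equally available antipodes delivers the (2S) series is used, as judged from the first run.

## Route

Step 1
Reactants: 1 phloroglucinol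
Product: 2 3,5-bis(methoxymethoxy)phenol
Conditions: MOMCl (2.0 equiv), i-Pr2NEt (2.2 equiv), DMF, 0 °C → rt; chromatography
Reagents that add atoms: chloromethyl methyl ether (MOMCl), COCCl
Why: Williamson-type O-alkylation of a triphenol whose three hydroxyls are equivalent is only statistical in degree, so the sole by-products should be the mono- and tris-ethers, which are separable by chromatography and recyclable.

Step 2
Reactants: 2 3,5-bis(methoxymethoxy)phenol
Product: 3 [3,5-bis(methoxymethoxy)phenoxy]triisopropylsilane
Conditions: TIPSCl, imidazole, DMF, rt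
Reagents that add atoms: chlorotriisopropylsilane (TIPSCl), CC(C)[Si](Cl)(C(C)C)C(C)C
Why: Imidazole-promoted silylation of the one remaining phenol installs a bulky group that resists n-BuLi and shields its two flanking ring positions in the next step.

Step 3
Reactants: 3 [3,5-bis(methoxymethoxy)phenoxy]triisopropylsilane; 4 geranyl bromide
Product: 6 [4-geranyl-3,5-bis(methoxymethoxy)phenoxy]triisopropylsilane, via aryllithium 5 (not isolated)
Conditions: n-BuLi (1.1 equiv), THF, 0 °C, 1 h; then 4, −78 °C → rt
Reagents that add atoms: none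
Why: In this directed ortho-metalation the two MOM ethers cooperatively chelate lithium at the C–H between them, and SN2 allylation by the primary allylic bromide keeps the E alkene and places the geranyl group on the symmetry axis of ring A (future C6).

Step 4
Reactants: 6 [4-geranyl-3,5-bis(methoxymethoxy)phenoxy]triisopropylsilane
Product: 7 4-geranyl-3,5-bis(methoxymethoxy)phenol
Conditions: TBAF, AcOH (1:1), THF, 0 °C → rt
Reagents that add atoms: none
Why: Fluoride-mediated cleavage of the aryl silyl ether is selective over MOM ethers and alkenes, and the acetic acid keeps the electron-rich phenol protonated and so less prone to air oxidation.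

Step 5
Reactants: 7 4-geranyl-3,5-bis(methoxymethoxy)phenol
Product: 9 3-geranyl-6-hydroxy-2,4-bis(methoxymethoxy)benzaldehyde, via salicyl alcohol 8 (not isolated)
Conditions: MgCl2 (anhydrous), Et3N, (CH2O)n, THF, reflux; aq NH4Cl
Reagents that add atoms: paraformaldehyde (reacts as formaldehyde), C=O
Why: In the Casnati–Skattebøl ortho-formylation the magnesium phenoxide delivers formaldehyde only ortho to oxygen and a second formaldehyde oxidises the salicyl alcohol by Oppenauer-type hydride transfer, and since the two ortho sites are equivalent and the para site is blocked only one aldehyde can form.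

Step 6
Reactants: 9 3-geranyl-6-hydroxy-2,4-bis(methoxymethoxy)benzaldehyde; 10 trimethyl orthoformate
Product: 11 3-geranyl-6-hydroxy-2,4-bis(methoxymethoxy)benzaldehyde dimethyl acetal
Conditions: HC(OMe)3 (5 equiv), PPTS (5 mol %), MeOH, rt; Et3N quench, concentration, filtration through basic alumina, used at once
Reagents that add atoms: methanol (solvent, its methoxy groups exchange with those of 10), CO
Why: This acid-catalysed acetalisation is driven by the orthoformate as irreversible water scavenger, the electron-rich ring speeds oxocarbenium formation so that a pyridinium-strength acid harmless to aryl MOM ethers should suffice, and the amine quench before concentration keeps the labile hydroxy acetal from ionising.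

Step 7
Reactants: 11 3-geranyl-6-hydroxy-2,4-bis(methoxymethoxy)benzaldehyde dimethyl acetal; 12 4-vinyl-2,6-dimethoxyphenol (4-vinylsyringol)
Product: 15 (2S,4S)-6-geranyl-2-(4-hydroxy-3,5-dimethoxyphenyl)-4-methoxy-5,7-bis(methoxymethoxy)chroman (2,4-cis), via methoxy ortho-quinone methide 13 (not isolated), via para-quinone methide 14 (not isolated)
Conditions: TRIP [3,3'-bis(2,4,6-triisopropylphenyl)-1,1'-binaphthyl-2,2'-diyl hydrogen phosphate] (10 mol %, in the enantiomer that leads to the (2S) series), 12 (2 equiv), 5 Å MS, toluene/CH2Cl2, −40 °C, slow addition of 11; Et3N quench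
Reagents that add atoms: none
Why: Proposed new method: the phosphoric acid protonates an acetal oxygen of 11, methanol leaves (and is taken up by the sieves), and the 4-methoxy ortho-quinone methide 13, a push–pull stabilised oxocarbenium phenol in its protonated form, stays hydrogen-bonded to the chiral phosphate, whose second oxygen binds the 4'-OH of 12. The CH2 terminus of 12, pushed by that para hydroxyl, attacks C4 to form C3–C4 and para-quinone methide 14, and the ring A oxygen then adds to the exocyclic carbon C2 of 14 in a 6-exo-trig closure of ring C (O1–C2), so the overall event is a stepwise inverse-electron-demand oxa-[4+2]. The closest known reaction types are the racemic Lewis acid-mediated three-component union of salicylaldehydes, trimethyl orthoformate and styrenes to 2,4-cis-4-methoxyflavans and the chiral phosphoric acid-catalysed [4+2] of ortho-quinone methides from ortho-hydroxybenzyl alcohols with hydroxystyrenes; new here is an acetal-derived alkoxy quinone methide in an enantioselective intermolecular reaction. The face of C4 that is attacked is chosen by the 2,4,6-triisopropylphenyl walls of the doubly hydrogen-bonded ion pair, and C2 follows inside the same ion pair through a chair-like closure with aryl and methoxy both pseudo-equatorial, which should give the 2,4-cis (2S,4S) isomer; only C2 matters, because C4 is flattened in step 10. Regiochemistry (aryl-bearing carbon on O1) is secured by the polarisation of the styrene, since only its terminal carbon is nucleophilic and only its benzylic carbon can carry the positive charge. Chemoselectivity rests on the acetal ionising far more easily than the MOM ethers or the C4–OMe of 15 at −40 °C, and on the hydrogen-bond-activated hydroxystyrene, used in excess against slowly added 11, outcompeting the trisubstituted geranyl alkenes and the ring A C8–H as nucleophile.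

Step 8
Reactants: 15 (2S,4S)-6-geranyl-2-(4-hydroxy-3,5-dimethoxyphenyl)-4-methoxy-5,7-bis(methoxymethoxy)chroman
Product: 16 (2S,4S)-2-[4-(tert-butyldimethylsilyloxy)-3,5-dimethoxyphenyl]-6-geranyl-4-methoxy-5,7-bis(methoxymethoxy)chroman
Conditions: TBSCl, imidazole, DMAP (cat.), DMF, rt
Reagents that add atoms: tert-butylchlorodimethylsilane (TBSCl), CC(C)(C)[Si](C)(C)Cl
Why: Imidazole-promoted silylation of the only free hydroxyl runs under mildly basic conditions that cannot ionise C4–OMe, and it masks the oxidation-prone syringyl phenol and lowers the tendency of O1–C2 to open before the acidic and oxidative steps.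

Step 9
Reactants: 16 (2S,4S)-2-[4-(tert-butyldimethylsilyloxy)-3,5-dimethoxyphenyl]-6-geranyl-4-methoxy-5,7-bis(methoxymethoxy)chroman
Product: 17 (2S)-2-[4-(tert-butyldimethylsilyloxy)-3,5-dimethoxyphenyl]-6-geranyl-5,7-bis(methoxymethoxy)chroman-4-ol (C4 epimers, used crude)
Conditions: PPTS (20 mol %), acetone/H2O (4:1), high dilution, rt
Reagents that add atoms: water, O
Why: This is an SN1 solvolysis of a benzylic ether in which ionisation at C4 is assisted by three conjugated oxygen donors (O1 on C8a, OMOM on C5 and C7), so a pyridinium buffer should exchange OMe for OH while aryl MOM, aryl TBS and the alkenes stay untouched, excess water drives the exchange, dilution disfavours attack by C8–H of a second molecule, and C2 is not involved.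

Step 10
Reactants: 17 (2S)-2-[4-(tert-butyldimethylsilyloxy)-3,5-dimethoxyphenyl]-6-geranyl-5,7-bis(methoxymethoxy)chroman-4-ol
Product: 18 (2S)-2-[4-(tert-butyldimethylsilyloxy)-3,5-dimethoxyphenyl]-6-geranyl-5,7-bis(methoxymethoxy)chroman-4-one
Conditions: Dess–Martin periodinane, NaHCO3, CH2Cl2, 0 °C → rt
Reagents that add atoms: none
Why: The bicarbonate-buffered Dess–Martin oxidation of a secondary benzylic alcohol spares trisubstituted alkenes, MOM and silyl ethers, merges both C4 epimers into one ketone, and offers no base strong enough for the retro-oxa-Michael opening that would scramble C2.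

Step 11
Reactants: 18 (2S)-2-[4-(tert-butyldimethylsilyloxy)-3,5-dimethoxyphenyl]-6-geranyl-5,7-bis(methoxymethoxy)chroman-4-one
Product: 19 (2S)-6-geranyl-2-(4-hydroxy-3,5-dimethoxyphenyl)-5,7-bis(methoxymethoxy)chroman-4-one
Conditions: TBAF, AcOH (1:1.2), THF, 0 °C
Reagents that add atoms: none
Why: In this fluoride-mediated desilylation the acetic acid protonates the liberated 4'-phenoxide at once, so that it cannot expel O1 through a para-quinone methide and racemise C2.

Step 12
Reactants: 19 (2S)-6-geranyl-2-(4-hydroxy-3,5-dimethoxyphenyl)-5,7-bis(methoxymethoxy)chroman-4-one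
Product: 20 (2S)-6-geranyl-5,7-dihydroxy-2-(4-hydroxy-3,5-dimethoxyphenyl)chroman-4-one (target)
Conditions: HCl (about 1 M), MeOH, 40 °C, stopped at full conversion
Reagents that add atoms: none
Why: Acid-catalysed transacetalisation of the aryl MOM ethers to dimethoxymethane is the usual unmasking for prenylated and geranylated flavanones, the acidic medium avoids the base-induced chalcone equilibrium that erodes C2, and moderate temperature with short contact should keep the 5-OH and 7-OH from adding to the geranyl alkene.

## Compound list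

1 | phloroglucinol | Oc1cc(O)cc(O)c1 | starting material
2 | 3,5-bis(methoxymethoxy)phenol | COCOc1cc(O)cc(OCOC)c1 | intermediate
3 | [3,5-bis(methoxymethoxy)phenoxy]triisopropylsilane | COCOc1cc(OCOC)cc(O[Si](C(C)C)(C(C)C)C(C)C)c1 | intermediate
4 | geranyl bromide, (2E)-1-bromo-3,7-dimethylocta-2,6-diene | CC(C)=CCC/C(C)=C/CBr | starting material
5 | 2,6-bis(methoxymethoxy)-4-(triisopropylsilyloxy)phenyllithium | [Li]c1c(OCOC)cc(O[Si](C(C)C)(C(C)C)C(C)C)cc1OCOC | intermediate
6 | [4-geranyl-3,5-bis(methoxymethoxy)phenoxy]triisopropylsilane | COCOc1cc(O[Si](C(C)C)(C(C)C)C(C)C)cc(OCOC)c1C/C=C(\C)CCC=C(C)C | intermediate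
7 | 4-geranyl-3,5-bis(methoxymethoxy)phenol | COCOc1cc(O)cc(OCOC)c1C/C=C(\C)CCC=C(C)C | intermediate
8 | 4-geranyl-2-(hydroxymethyl)-3,5-bis(methoxymethoxy)phenol (present as its magnesium salt, drawn neutral) | OCc1c(O)cc(OCOC)c(C/C=C(\C)CCC=C(C)C)c1OCOC | intermediate
9 | 3-geranyl-6-hydroxy-2,4-bis(methoxymethoxy)benzaldehyde | O=Cc1c(O)cc(OCOC)c(C/C=C(\C)CCC=C(C)C)c1OCOC | intermediate
10 | trimethyl orthoformate | COC(OC)OC | starting material
11 | 3-geranyl-6-hydroxy-2,4-bis(methoxymethoxy)benzaldehyde dimethyl acetal | COC(OC)c1c(O)cc(OCOC)c(C/C=C(\C)CCC=C(C)C)c1OCOC | intermediate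
12 | 4-vinyl-2,6-dimethoxyphenol (4-vinylsyringol) | C=Cc1cc(OC)c(O)c(OC)c1 | starting material
13 | 4-geranyl-6-(methoxymethylidene)-3,5-bis(methoxymethoxy)cyclohexa-2,4-dien-1-one | COC=C1C(=O)C=C(OCOC)C(C/C=C(\C)CCC=C(C)C)=C1OCOC | intermediate
14 | 4-{(3S)-3-[3-geranyl-6-hydroxy-2,4-bis(methoxymethoxy)phenyl]-3-methoxypropylidene}-2,6-dimethoxycyclohexa-2,5-dien-1-one | CO[C@@H](CC=C1C=C(OC)C(=O)C(OC)=C1)c1c(O)cc(OCOC)c(C/C=C(\C)CCC=C(C)C)c1OCOC | intermediate
15 | (2S,4S)-6-geranyl-2-(4-hydroxy-3,5-dimethoxyphenyl)-4-methoxy-5,7-bis(methoxymethoxy)chroman (2,4-cis) | COc1cc([C@@H]2C[C@H](OC)c3c(cc(OCOC)c(C/C=C(\C)CCC=C(C)C)c3OCOC)O2)cc(OC)c1O | intermediate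
16 | (2S,4S)-2-[4-(tert-butyldimethylsilyloxy)-3,5-dimethoxyphenyl]-6-geranyl-4-methoxy-5,7-bis(methoxymethoxy)chroman | COc1cc([C@@H]2C[C@H](OC)c3c(cc(OCOC)c(C/C=C(\C)CCC=C(C)C)c3OCOC)O2)cc(OC)c1O[Si](C)(C)C(C)(C)C | intermediate
17 | (2S)-2-[4-(tert-butyldimethylsilyloxy)-3,5-dimethoxyphenyl]-6-geranyl-5,7-bis(methoxymethoxy)chroman-4-ol (C4 epimers) | COc1cc([C@@H]2CC(O)c3c(cc(OCOC)c(C/C=C(\C)CCC=C(C)C)c3OCOC)O2)cc(OC)c1O[Si](C)(C)C(C)(C)C | intermediate
18 | (2S)-2-[4-(tert-butyldimethylsilyloxy)-3,5-dimethoxyphenyl]-6-geranyl-5,7-bis(methoxymethoxy)chroman-4-one | COc1cc([C@@H]2CC(=O)c3c(cc(OCOC)c(C/C=C(\C)CCC=C(C)C)c3OCOC)O2)cc(OC)c1O[Si](C)(C)C(C)(C)C | intermediate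
19 | (2S)-6-geranyl-2-(4-hydroxy-3,5-dimethoxyphenyl)-5,7-bis(methoxymethoxy)chroman-4-one | COc1cc([C@@H]2CC(=O)c3c(cc(OCOC)c(C/C=C(\C)CCC=C(C)C)c3OCOC)O2)cc(OC)c1O | intermediate
20 | (2S)-6-geranyl-5,7-dihydroxy-2-(4-hydroxy-3,5-dimethoxyphenyl)chroman-4-one (CNP0372687.1) | COc1cc([C@@H]2CC(=O)c3c(cc(O)c(C/C=C(\C)CCC=C(C)C)c3O)O2)cc(OC)c1O | target

## Step count and risks

Total step count: 12. Longest linear sequence: 12 steps (1 → 20); compounds 4, 10 and 12 are purchased.

**1. Step 7.**
- What may go wrong: poor facial selectivity in the ion pair; erosion of C2 by reversible acid opening of O1–C2; self-condensation of the quinone methide through ring A C8–H; acid-induced oligomerisation of the styrene.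
- The fallback is a chalcone route with kinetic resolution, all known chemistry. It sets out from aldehyde 9 and comes back to the route at target 20.
- MeMgBr (2.2 equiv, THF, 0 °C) adds to 9 to give 1-[3-geranyl-6-hydroxy-2,4-bis(methoxymethoxy)phenyl]ethanol F1. MnO2 in CH2Cl2 oxidises it to 1-[3-geranyl-6-hydroxy-2,4-bis(methoxymethoxy)phenyl]ethanone F2.
- Purchased syringaldehyde is converted with MOMCl/i-Pr2NEt into 3,5-dimethoxy-4-(methoxymethoxy)benzaldehyde F3.
- Claisen–Schmidt condensation of the ketone and this aldehyde (KOH, EtOH, rt) gives the (E)-2'-hydroxychalcone F4. NaOAc in refluxing EtOH closes ring C by oxa-Michael addition to the racemic tris-MOM flavanone F5.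
- Noyori asymmetric transfer hydrogenation follows, with RuCl[(R,R)-TsDPEN](p-cymene) or its antipode, chosen so that the (2R)-ketone is consumed faster (HCO2H/Et3N, EtOAc). It is run as a kinetic resolution to about half conversion.
- This should leave the (2S)-tris-MOM flavanone F6 beside the (2R,4R)-cis-flavan-4-ol F7, which is removed by chromatography. HCl/MeOH as in step 12 then gives 20.

**2. Step 9.**
- What may go wrong: elimination of the ionised C4 centre to the flav-3-ene; interflavan C4–C8 coupling; transacetalisation of the new C4–OH onto the neighbouring C5–OMOM.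
- The fallback replaces substitution followed by oxidation with a single oxidative cleavage. It sets out from 16 and comes back at 18.
- DDQ in CH2Cl2/pH 7 buffer at 0 °C abstracts hydride from C4–H of the electron-rich benzylic methyl ether. Water adds, and the hemiketal loses methanol to give the ketone directly.
- C4–H should be the preferred site because the resulting cation carries the methoxy group as well as three ring oxygen donors. The doubly activated geranyl CH2 has to be watched.
- The fallback makes no compound outside the list (F0).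

**3. Step 6.**
- What may go wrong: incomplete acetalisation of the hydrogen-bonded push–pull aldehyde; premature loss of methanol from the hydroxy acetal during isolation, with self-condensation.
- The fallback forms the acetal with the phenol masked and frees the phenol under base, where an acetal is inert. It sets out from 9 and comes back at 11.
- Ac2O/pyridine/DMAP gives 2-formyl-4-geranyl-3,5-bis(methoxymethoxy)phenyl acetate F8, which has no hydrogen bond and no route to a quinone methide.
- HC(OMe)3 with catalytic PPTS in MeOH then gives 2-(dimethoxymethyl)-4-geranyl-3,5-bis(methoxymethoxy)phenyl acetate F9.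
- K2CO3 in MeOH at 0 °C, followed by a pH 8 work-up, releases 11.

## Further compounds

F1 | step 7 | 1-[3-geranyl-6-hydroxy-2,4-bis(methoxymethoxy)phenyl]ethanol (racemic) | CC(O)c1c(O)cc(OCOC)c(C/C=C(\C)CCC=C(C)C)c1OCOC
F2 | step 7 | 1-[3-geranyl-6-hydroxy-2,4-bis(methoxymethoxy)phenyl]ethanone | CC(=O)c1c(O)cc(OCOC)c(C/C=C(\C)CCC=C(C)C)c1OCOC
F3 | step 7 | 3,5-dimethoxy-4-(methoxymethoxy)benzaldehyde | COCOc1c(OC)cc(C=O)cc1OC
F4 | step 7 | (E)-1-[3-geranyl-6-hydroxy-2,4-bis(methoxymethoxy)phenyl]-3-[3,5-dimethoxy-4-(methoxymethoxy)phenyl]prop-2-en-1-one | COCOc1c(OC)cc(/C=C/C(=O)c2c(O)cc(OCOC)c(C/C=C(\C)CCC=C(C)C)c2OCOC)cc1OC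
F5 | step 7 | racemic 2-[3,5-dimethoxy-4-(methoxymethoxy)phenyl]-6-geranyl-5,7-bis(methoxymethoxy)chroman-4-one | COCOc1c(OC)cc(C2CC(=O)c3c(cc(OCOC)c(C/C=C(\C)CCC=C(C)C)c3OCOC)O2)cc1OC
F6 | step 7 | (2S)-2-[3,5-dimethoxy-4-(methoxymethoxy)phenyl]-6-geranyl-5,7-bis(methoxymethoxy)chroman-4-one | COCOc1c(OC)cc([C@@H]2CC(=O)c3c(cc(OCOC)c(C/C=C(\C)CCC=C(C)C)c3OCOC)O2)cc1OC
F7 | step 7 | (2R,4R)-2-[3,5-dimethoxy-4-(methoxymethoxy)phenyl]-6-geranyl-5,7-bis(methoxymethoxy)chroman-4-ol (2,4-cis) | COCOc1c(OC)cc([C@H]2C[C@@H](O)c3c(cc(OCOC)c(C/C=C(\C)CCC=C(C)C)c3OCOC)O2)cc1OC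
F0 | step 9 | none | none
F8 | step 6 | 2-formyl-4-geranyl-3,5-bis(methoxymethoxy)phenyl acetate | CC(=O)Oc1cc(OCOC)c(C/C=C(\C)CCC=C(C)C)c(OCOC)c1C=O
F9 | step 6 | 2-(dimethoxymethyl)-4-geranyl-3,5-bis(methoxymethoxy)phenyl acetate | CC(=O)Oc1cc(OCOC)c(C/C=C(\C)CCC=C(C)C)c(OCOC)c1C(OC)OC
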